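The target cannot outrun its partner: with the main step alone, partner and solid substrate going one to one into target, 0.125 M of partner on 0.25 M of solid substrate makes 50.0% of the solid substrate charged. These were the flasks and the earlier runs, and this was what I had to say.

in all of them: solid substrate 0.25 M

| run | partner | second substrate | remark | time |
|---|---|---|---|---|
| maple | 0.125 M | 0.50 M | run made earlier |  |
| alder | 0.17 M | 0.50 M | run made earlier |  |
| oak | 0.28 M | 0.50 M | run made earlier |  |
| larch | 0.125 M | 1 M | run made earlier |  |
| violet | 0.125 M (fed, over 4.0 h) | 0.500 M | all else is in the flask from the start; the feed brings no volume worth counting | 10 h |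
| ochre | 0.125 M | 0.500 M | everything together at the start | 10 h |
| teal | 0.125 M | 0.500 M (fed, over 4.0 h) | all else is in the flask from the start; the feed brings no volume worth counting | 10 h |

- maple (time / h: target / %): 0.833: 16; 1.50: 23; 2.50: 25; 3.00: 26; 4.00: 27; 5.00: 23; 6.00: 22
- alder (time / h: target / %): 0.667: 13; 2.00: 31; 3.00: 38; 5.00: 31; 8.00: 33; 10.0: 28; 12.0: 32
- oak (time / h: target / %): 0.667: 30; 2.00: 50; 3.00: 55; 5.00: 57; 8.00: 56; 10.0: 54; 12.0: 51
- larch (time / h: target / %): 1.00: 11; 2.00: 16; 3.00: 18; 6.00: 16; 12.0: 16

(standard deviation of a reading: 2 percentage points)

- solid, in amounts per volume of the solution: solid substrate
- the earlier runs were read with a standard deviation of 2 percentage points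
- at the start none of the solid substrate is in solution
- a reading or a percentage of target counts all its forms, free or not

* which flask leads in amount of target, in percent of the solid substrate charged ("all alike" within 1.5 percentage points) (violet / ochre / teal / all alike)
* how much target is there at the end, in percent of the solid substrate charged: violet
* how much target is there at the end, in percent of the solid substrate charged: ochre
* how much target is there at the end, in percent of the solid substrate charged: teal

Maple read about 25% at 2.50 h, so 0.500 of its partner became target, and larch, with twice the second substrate, kept 0.320. I therefore added one process, a loss of partner to second substrate. Dividing the rate of the main step by the rate of this loss removes time, which leaves a ratio that falls as [second substrate] rises. Maple gave the split concentration 0.500 M, the [second substrate] at which partner divides evenly between target and loss, and larch read 0.471 M. The share reaching target is then the split concentration over itself plus [second substrate].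

Taking [second substrate] at its charge of 0.500 M in ochre and violet alike, a simplification of mine, I reckoned that share as 0.500, or 25.0%. In teal, maple's first reading gave partner a total decay constant of 1.23 h⁻¹, and its productive part a lifetime of 1.63 h. Over that lifetime the feed delivers 0.204 M of second substrate, and counting all of it as free [second substrate], a rough stand-in of mine, I reckoned the share as 0.710, or 35.5%.

Then came the rest, a late loss of target that I read from oak, which kept 0.895 of its reading from 5.00 h to 12.0 h. My figures became 22.4% for ochre and violet and 31.8% for teal.

The forecast, reasoning that “the second substrate mainly destroys partner”, gave 24.5% for violet, 24% for ochre and 36% for teal, so teal led there as in my figures, though my teal stood lower than the forecast's.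

The flasks ended with 23.6% in violet, 21.2% in ochre and 32.8% in teal, and teal led.

    starting material + partner → target (k = 0.0880 M⁻¹ min⁻¹)
    solid substrate ⇌ starting material, rate k2*(cs2 - [starting material]) while solid is left; crystals form when [starting material] > cs2 (solubility = 0.110 M, k = 0.340 min⁻¹)
    starting material + second substrate → cross product (k = 0.00470 M⁻¹ min⁻¹)
    second substrate + target ⇌ idle adduct, settled at all times (K = 53.0 M⁻¹)
    starting material + target → side product (k = 0.0640 M⁻¹ min⁻¹)
    second substrate + partner → second product (k = 0.0200 M⁻¹ min⁻¹)

In teal the main step gave partner a half-life of 1.2 h at 0.319 h, shorter than the 4.0 h feed of second substrate, and teal ended with 0.0233 M of second product against 0.0608 M in ochre. That ochre amount stands beside the 0.0625 M of lost partner from the split concentration. The neighbour flask, teal with 1.0 M of solid substrate, again held 0.0233 M of second product. My teal share and trim, set on that larger charge, give 7.95% target, and that flask held 7.95%.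

The readings stem from a simulated flask with made-up constants.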